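**Plan**

1. Retrosynthetic cuts, in order: the O‑benzyl bond on C6; the three ring bonds O1–C2, C2–C3 and C4–O(enol) of the furanone, which removes C2 and two oxygens as CO2 and leaves an open‑chain γ‑hydroxy ynone; C1′–C3 (acetylide plus Weinreb amide); C12′–C13′ of the side chain (copper‑catalysed alkyl–alkyl coupling).
2. Enabling feature: in the 3‑acyl‑4‑hydroxyfuran‑2(5H)‑one ring, the lactone carbonyl C2 and the enol oxygen on C4 together make up one CO2. With C3–C4 written as a triple bond, the acyclic 4‑hydroxy‑2‑yn‑1‑one already holds C1′, C3, C4, C5, C6 and the ring oxygen O1.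
3. Forward: the C17 anteiso acid is assembled and converted to its Weinreb amide; a benzyloxymethyl alkynyl ketone is reduced to the propargylic carbinol and desilylated; the two are joined at C1′–C3; the single ring (O1–C2–C3–C4–C5) is closed with CO2 in one flask; the benzyl group is removed last.
4. Stereochemistry: C14′ (S) is bought with (S)‑1‑bromo‑2‑methylbutane and no bond to it changes. C5 (S) is set as the (R)‑propargylic carbinol by Noyori transfer hydrogenation with the (S,S)‑TsDPEN ruthenium catalyst and carried through; R becomes S only because the CIP priorities change when the alkyne carbon becomes C4.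

Key step: step 7

Remark: numbering used is ring O1, C2 (lactone C=O), C3, C4 (enol carbon), C5, C6 (CH2O), and side chain C1′ (ketone) to C16′ with the methyl branch on C14′; the acyltetronic acids are drawn as the 4‑hydroxy enol, which stands for the set of rapidly interconverting chelated tautomers.

**Step 1**
Reactants: 1 (S)-1-bromo-2-methylbutane; 2 12-bromododecanoic acid
Product: 5 (S)-14-methylhexadecanoic acid, via (S)-2-methylbutylmagnesium bromide 3 (not isolated), via chloromagnesium 12-bromododecanoate 4 (not isolated)
Conditions: 1, Mg, THF, 45 °C; separately 2, MeMgCl (1.0 equiv), THF, −20 °C; Grignard solution (1.3 equiv) added, Li2CuCl4 (3 mol%), −20 °C → rt; 1 M HCl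
Reagents that add atoms: none
Why: Li2CuCl4‑catalysed alkyl–alkyl Grignard cross‑coupling (Kochi‑type) with the ω‑bromo acid masked as its magnesium carboxylate should form C12′–C13′, and the (S) center, β to magnesium, takes no part in any bond change.

**Step 2**
Reactants: 5 (S)-14-methylhexadecanoic acid
Product: 7 (S)-N-methoxy-N,14-dimethylhexadecanamide, via 1-[(S)-14-methylhexadecanoyl]imidazole 6 (not isolated)
Conditions: CDI (1,1′‑carbonyldiimidazole, 1.2 equiv), CH2Cl2, rt; then MeNH(OMe)·HCl (1.5 equiv), rt
Reagents that add atoms: N,O-dimethylhydroxylamine hydrochloride, CNOC.Cl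
Why: Carboxyl activation as the acyl imidazolide followed by aminolysis (Weinreb amide formation) leaves the remote stereocenter alone and installs an acyl donor that should accept exactly one acetylide.

**Step 3**
Reactants: 8 ethynyltrimethylsilane; 9 benzyloxyacetyl chloride
Product: 12 1-(benzyloxy)-4-(trimethylsilyl)but-3-yn-2-one, via lithium (trimethylsilyl)acetylide 10 (not isolated), via chloro[(trimethylsilyl)ethynyl]zinc 11 (not isolated)
Conditions: 8, n‑BuLi (1.05 equiv), THF, −78 °C; ZnCl2 (1.1 equiv), −78 → 0 °C; 9, Pd(PPh3)4 (3 mol%), 0 °C → rt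
Reagents that add atoms: none
Why: In this Negishi acylation the alkynylzinc chloride transmetalates to the acylpalladium chloride formed by oxidative addition of 9 to zerovalent palladium, and no amine base is present that could turn the α‑alkoxy acid chloride into a ketene.

**Step 4**
Reactants: 12 1-(benzyloxy)-4-(trimethylsilyl)but-3-yn-2-one
Product: 13 (R)-1-(benzyloxy)-4-(trimethylsilyl)but-3-yn-2-ol
Conditions: Ru[(S,S)-TsNCH(Ph)CH(Ph)NH](p-cymene) (1 mol%; base‑free amido complex made beforehand from RuCl[(S,S)-TsDPEN](p-cymene) and KOH), i‑PrOH, rt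
Reagents that add atoms: none
Why: In Noyori asymmetric transfer hydrogenation of an alkynyl ketone the alkyne plays the unsaturated group in the concerted hydride–proton transfer, so the (S,S)‑catalyst, which gives (S)‑4‑silylbut‑3‑yn‑2‑ols, should give the spatially analogous carbinol, here named (R) because CH2OBn outranks the alkynyl carbon.

**Step 5**
Reactants: 13 (R)-1-(benzyloxy)-4-(trimethylsilyl)but-3-yn-2-ol
Product: 14 (R)-1-(benzyloxy)but-3-yn-2-ol
Conditions: K2CO3 (0.2 equiv), MeOH, 0 °C → rt
Reagents that add atoms: none
Why: Methoxide‑catalysed protodesilylation cleaves only the C(sp)–SiMe3 bond and should leave the carbinol configuration and the benzyl ether intact.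

**Step 6**
Reactants: 14 (R)-1-(benzyloxy)but-3-yn-2-ol; 7 (S)-N-methoxy-N,14-dimethylhexadecanamide
Product: 16 (2R,18S)-1-(benzyloxy)-2-hydroxy-18-methylicos-3-yn-5-one, via dilithiated alkynol 15 (not isolated)
Conditions: 14 (1.2 equiv), n‑BuLi (2.4 equiv), THF, −78 → −40 °C; then 7, −78 → −10 °C; inverse quench into cold 1 M HCl
Reagents that add atoms: none
Why: In this Weinreb ketone synthesis with the O,C‑dilithiated propargylic alcohol only the acetylide carbon attacks the amide, the chelated tetrahedral adduct holds until the acidic quench (which also protonates the released amine so that it cannot add to the ynone), and the carbinol center is not involved.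

**Step 7**
Reactants: 16 (2R,18S)-1-(benzyloxy)-2-hydroxy-18-methylicos-3-yn-5-one; 17 carbon dioxide
Product: 20 (S)-5-[(benzyloxy)methyl]-4-hydroxy-3-[(S)-14-methylhexadecanoyl]furan-2(5H)-one, via alkylidene cyclic carbonate 18 (not isolated), via tert-butyl carbonate enolate 19 (not isolated)
Conditions: AgOAc (10 mol%), CO2 (1.0 MPa), toluene, 0 °C, then DBU (1,8‑diazabicyclo[5.4.0]undec‑7‑ene, 1.1 equiv) added last, 0 °C → rt; vent, argon purge; KOtBu (20 mol%), THF, rt → 40 °C; 1 M HCl
Reagents that add atoms: carbon dioxide (compound 17), O=C=O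
Why: Proposed new method: DBU and CO2 turn the carbinol of 16 into a carbonate anion whose terminal oxygen adds as an oxa‑Michael donor to C4, the β‑carbon of the AgOAc‑activated ynone (C4–O bond, 5‑exo‑dig, anti addition, then protonation at C3), giving the 4‑(acylmethylene)‑1,3‑dioxolan‑2‑one 18, which is the cyclic enol carbonate of a 1,3‑diketone. tert‑Butoxide then attacks the carbonate carbonyl and expels the diketone enolate, a far better leaving group than the secondary alkoxide, so the carbonate stays on O1 as in 19, and the central enolate carbon C3 attacks that carbonate carbonyl in a 5‑exo‑trig acyl substitution (C2–C3 bond) that releases tert‑butoxide and closes the furanone ring. The closest known reaction types are the AgOAc/DBU carboxylative cyclisation of propargylic alcohols with CO2 to α‑alkylidene cyclic carbonates, the alkoxide opening of such carbonates to β‑oxo carbonates, and the Claisen‑type enolate acylation by a carbonate that converts 2‑hydroxyacetophenones into 4‑hydroxycoumarins. No stereocenter is formed, and C5 is carried through because none of its bonds is broken and its hydrogen is only γ to the enone in 18 and sits next to an enolate, not a free ketone, in 19. The step needs carbonate formation at oxygen in preference to C‑carboxylation at C2′ or amidine‑induced isomerisation of the γ‑hydroxy ynone to an ene‑dione, which is secured by saturating the cold solution with CO2 before DBU is added so that the much more acidic carbinol is trapped as a weakly basic carbonate that cyclises intramolecularly. It also needs C‑ over O‑acylation in the second stage, which is secured because O‑acylation only returns 18 whereas C‑acylation gives the strongly acidic tetronic acid, whose deprotonation by DBU makes the closure irreversible and keeps tert‑butoxide catalytic.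

**Step 8**
Reactants: 20 (S)-5-[(benzyloxy)methyl]-4-hydroxy-3-[(S)-14-methylhexadecanoyl]furan-2(5H)-one
Product: 21 (S)-4-hydroxy-5-(hydroxymethyl)-3-[(S)-14-methylhexadecanoyl]furan-2(5H)-one (CNP0271893.1)
Conditions: H2 (1 atm), 10% Pd/C, EtOAc, rt
Reagents that add atoms: none
Why: Catalytic hydrogenolysis should cleave the benzylic C–O bond on Pd/C while the tetrasubstituted, chelated enol double bond of the acyltetronic acid and both stereocenters are unaffected under one atmosphere of hydrogen.

**Compound list**

1 | (S)-1-bromo-2-methylbutane | CC[C@H](C)CBr | starting material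
2 | 12-bromododecanoic acid | OC(=O)CCCCCCCCCCCBr | starting material
3 | (S)-2-methylbutylmagnesium bromide | CC[C@H](C)C[Mg]Br | intermediate
4 | chloromagnesium 12-bromododecanoate | BrCCCCCCCCCCCC(=O)O[Mg]Cl | intermediate
5 | (S)-14-methylhexadecanoic acid | CC[C@H](C)CCCCCCCCCCCCC(=O)O | intermediate
6 | 1-[(S)-14-methylhexadecanoyl]-1H-imidazole | CC[C@H](C)CCCCCCCCCCCCC(=O)n1ccnc1 | intermediate
7 | (S)-N-methoxy-N,14-dimethylhexadecanamide | CC[C@H](C)CCCCCCCCCCCCC(=O)N(C)OC | intermediate
8 | ethynyltrimethylsilane | C#C[Si](C)(C)C | starting material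
9 | benzyloxyacetyl chloride | ClC(=O)COCc1ccccc1 | starting material
10 | lithium (trimethylsilyl)acetylide | [Li]C#C[Si](C)(C)C | intermediate
11 | chloro[(trimethylsilyl)ethynyl]zinc | Cl[Zn]C#C[Si](C)(C)C | intermediate
12 | 1-(benzyloxy)-4-(trimethylsilyl)but-3-yn-2-one | C[Si](C)(C)C#CC(=O)COCc1ccccc1 | intermediate
13 | (R)-1-(benzyloxy)-4-(trimethylsilyl)but-3-yn-2-ol | C[Si](C)(C)C#C[C@@H](O)COCc1ccccc1 | intermediate
14 | (R)-1-(benzyloxy)but-3-yn-2-ol | C#C[C@@H](O)COCc1ccccc1 | intermediate
15 | O,C-dilithiated (R)-1-(benzyloxy)but-3-yn-2-ol (lithium alkoxide, lithium acetylide) | [Li]C#C[C@@H](O[Li])COCc1ccccc1 | intermediate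
16 | (2R,18S)-1-(benzyloxy)-2-hydroxy-18-methylicos-3-yn-5-one | CC[C@H](C)CCCCCCCCCCCCC(=O)C#C[C@@H](O)COCc1ccccc1 | intermediate
17 | carbon dioxide | O=C=O | starting material
18 | (S,Z)-4-[(benzyloxy)methyl]-5-[(S)-15-methyl-2-oxoheptadecylidene]-1,3-dioxolan-2-one | CC[C@H](C)CCCCCCCCCCCCC(=O)/C=C1\OC(=O)O[C@H]1COCc2ccccc2 | intermediate
19 | tert-butyl (2S,18S)-1-(benzyloxy)-18-methyl-3,5-dioxoicosan-2-yl carbonate (formed as its enolate; neutral diketone drawn) | CC[C@H](C)CCCCCCCCCCCCC(=O)CC(=O)[C@H](COCc1ccccc1)OC(=O)OC(C)(C)C | intermediate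
20 | (S)-5-[(benzyloxy)methyl]-4-hydroxy-3-[(S)-14-methylhexadecanoyl]furan-2(5H)-one | CC[C@H](C)CCCCCCCCCCCCC(=O)C1=C(O)[C@H](COCc2ccccc2)OC1=O | intermediate
21 | (S)-4-hydroxy-5-(hydroxymethyl)-3-[(S)-14-methylhexadecanoyl]furan-2(5H)-one | CC[C@H](C)CCCCCCCCCCCCC(=O)C1=C(O)[C@H](CO)OC1=O | target

**Step count**

Total: 8 steps. Longest linear sequence: 6 steps (steps 3, 4, 5, 6, 7, 8, from 8 and 9); the side‑chain branch (steps 1 and 2) joins at step 6.

**Steps most likely to fail**

Step 7 (proposed new method). Four processes could defeat it: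
- isomerisation of the γ‑hydroxy ynone by the amidine before CO2 is captured;
- loss of CO2 from the opened carbonate if water is present, which amounts to net hydration;
- slow C‑acylation of the stabilised enolate by the hindered tert‑butyl carbonate;
- epimerisation at C5 or β‑elimination of benzyl alkoxide if alkoxide is in excess.

The fallback uses the known Lacey–Dieckmann route to 3‑acyltetronic acids; it sets out from acid 5 and comes back to the route at 20. Acid 5 is condensed with Meldrum's acid (2,2‑dimethyl‑1,3‑dioxane‑4,6‑dione; DCC, DMAP, CH2Cl2, 0 °C → rt) to give the acyl Meldrum's acid 5-[(S)-1-hydroxy-14-methylhexadecylidene]-2,2-dimethyl-1,3-dioxane-4,6-dione F1. The hydroxy ester partner comes from commercial O‑benzyl‑L‑serine. Diazotisation with retention (NaNO2, 1 M H2SO4, 0 °C → rt) should give (S)-3-(benzyloxy)-2-hydroxypropanoic acid F2, and Fischer esterification (MeOH, cat. H2SO4) then gives methyl (S)-3-(benzyloxy)-2-hydroxypropanoate F3. Heating F1 with F3 in toluene at 110 °C traps the acylketene as methyl (S)-3-(benzyloxy)-2-{[(S)-16-methyl-3-oxooctadecanoyl]oxy}propanoate F4. Dieckmann cyclisation (Bu4NF, THF, rt; then 1 M HCl) closes C3–C4 and should give 20.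

Step 6. Three processes could defeat it: incomplete acylation if the dianion is poorly soluble, enolisation of the amide by the acetylide, and conjugate addition of the released amine or base‑induced isomerisation of the hydroxy ynone during the quench. The fallback protects the carbinol and uses a palladium/copper acylation; it sets out from 14 (with acid 5) and comes back at 16. Silylation of 14 (t‑BuMe2SiCl, imidazole, DMF) gives tert-butyl{[(R)-1-(benzyloxy)but-3-yn-2-yl]oxy}dimethylsilane F5. Acid 5 with (COCl)2 and catalytic DMF in CH2Cl2 gives (S)-14-methylhexadecanoyl chloride F6. Acyl Sonogashira coupling of F5 and F6 (PdCl2(PPh3)2, CuI, Et3N, THF, rt) should give (2R,18S)-1-(benzyloxy)-2-[(tert-butyldimethylsilyl)oxy]-18-methylicos-3-yn-5-one F7. Non‑basic desilylation with HF·pyridine in THF then returns 16.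

Step 3. Two processes could defeat it: decarbonylation of the α‑alkoxy acylpalladium intermediate, and conjugate addition of the alkynylzinc to the ynone formed. The fallback replaces the cross‑coupling by an addition to an amide; it sets out from 9 and comes back at 12. Treating 9 with MeNH(OMe)·HCl and pyridine in CH2Cl2 at 0 °C gives 2-(benzyloxy)-N-methoxy-N-methylacetamide F8. Addition of lithium acetylide 10 (from 8 and n‑BuLi) to F8 in THF at −78 → 0 °C, with an acidic quench, should give 12.

**Further compounds**

F1 | step 7 | 5-[(S)-1-hydroxy-14-methylhexadecylidene]-2,2-dimethyl-1,3-dioxane-4,6-dione | CC[C@H](C)CCCCCCCCCCCCC(O)=C1C(=O)OC(C)(C)OC1=O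
F2 | step 7 | (S)-3-(benzyloxy)-2-hydroxypropanoic acid | OC(=O)[C@H](COCc1ccccc1)O
F3 | step 7 | methyl (S)-3-(benzyloxy)-2-hydroxypropanoate | COC(=O)[C@H](COCc1ccccc1)O
F4 | step 7 | methyl (S)-3-(benzyloxy)-2-{[(S)-16-methyl-3-oxooctadecanoyl]oxy}propanoate | CC[C@H](C)CCCCCCCCCCCCC(=O)CC(=O)O[C@@H](COCc1ccccc1)C(=O)OC
F5 | step 6 | tert-butyl{[(R)-1-(benzyloxy)but-3-yn-2-yl]oxy}dimethylsilane | C#C[C@@H](O[Si](C)(C)C(C)(C)C)COCc1ccccc1
F6 | step 6 | (S)-14-methylhexadecanoyl chloride | CC[C@H](C)CCCCCCCCCCCCC(=O)Cl
F7 | step 6 | (2R,18S)-1-(benzyloxy)-2-[(tert-butyldimethylsilyl)oxy]-18-methylicos-3-yn-5-one | CC[C@H](C)CCCCCCCCCCCCC(=O)C#C[C@@H](O[Si](C)(C)C(C)(C)C)COCc1ccccc1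
F8 | step 3 | 2-(benzyloxy)-N-methoxy-N-methylacetamide | CON(C)C(=O)COCc1ccccc1
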